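**Decisive age.** 6.00 d is the catalyst age of winter: the mean time the charge has spent in the flask, multiplied by free catalyst relative to the beta run. It is a mean residence time scaled by catalyst. You read the beta curve at that age.

| setting | beta | gamma | delta | zeta | winter | summer | noon |
|---|---|---|---|---|---|---|---|
| starting material | 0.020 M | 0.028 M | 0.044 M | 0.020 M | 0.020 M (fed, over 8.00 d) | 0.020 M | 0.020 M |
| free catalyst | 1 mM | 1 mM | 1 mM | 2 mM | 1.0 mM | 1.0 mM | 1.0 mM |
| remark | run made earlier | run made earlier | run made earlier | run made earlier | all but starting material at the start; starting material goes in evenly over 8.00 d, the run ends at 10 d | a closed flask charged with all of it at once and left for 10 d | a single well-mixed tank run continuously and read at steady state, 10 d in it on average |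
| time |  |  |  |  | 10 d | 10 d |  |

| run | time / d | target / % | starting material / % |
|---|---|---|---|
| beta | 1.67 | 7.4 | 88.8 |
| beta | 3.00 | 13.9 | 86.9 |
| beta | 5.00 | 21.3 | 77.3 |
| beta | 6.00 | 22.5 | 75.8 |
| beta | 8.00 | 25.9 | 72.6 |
| beta | 10.0 | 30.1 | 69.3 |
| gamma | 0.833 | 1.2 | 95.2 |
| gamma | 1.25 | 4.8 | 93.1 |
| gamma | 2.00 | 7.2 | 88.1 |
| gamma | 4.00 | 14.7 | 84.2 |
| gamma | 6.00 | 21.3 | 77.1 |
| gamma | 10.0 | 28.3 | 70.2 |
| delta | 0.833 | 0.9 | 94.7 |
| delta | 1.25 | 4.6 | 93.3 |
| delta | 2.00 | 6.1 | 93.8 |
| delta | 4.00 | 11.7 | 85.1 |
| delta | 6.00 | 15.5 | 81.0 |
| delta | 10.0 | 25.0 | 74.0 |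
| zeta | 2.08 | 17.3 | 79.0 |
| zeta | 4.00 | 26.6 | 68.7 |
| zeta | 6.00 | 31.6 | 65.9 |
| zeta | 8.00 | 35.1 | 62.1 |
| zeta | 10.0 | 37.8 | 58.4 |

(standard deviation of a reading: 1 percentage point)

* the set-up with the highest amount of target at the outlet or at the end, in percent of the starting material put in ("none" if the first two lie within 2 percentage points) (winter / summer / noon / none)
* amount of target at the outlet or at the end, in percent of the starting material put in, winter
* amount of target at the outlet or at the end, in percent of the starting material put in, summer
* amount of target at the outlet or at the end, in percent of the starting material put in, noon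

- the stated concentrations are those of everything mixed, before any reaction; amounts are the same in each set-up
- on the list of suspects stand: starting material + free catalyst <-> catalyst intermediate A; catalyst intermediate A <-> catalyst intermediate B; catalyst intermediate B <-> free catalyst + target
- the feed brings no volume worth counting
- the earlier runs were made in a closed, stirred flask

**Both ends.** Charged at once, starting material sits 10 d. Fed evenly up to the very end, it sits 5.00 d on average. Between these ends you subtract the mean entry time, 4.00 d for winter. Catalyst scales the clock: zeta reads 26.6 % at 4.00 d, and beta reads 25.9 % at 8.00 d.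

**Turned round.** On this rule, for winter to tie summer within 2 percentage points, beta would have to rise less than that from 6.00 d to 10.0 d. It rises 7.6 points. A thin early flask might repay some of this. But beta leads delta at 10.0 d by 5.1 points, across a charge ratio of 2.20, and that lead is smaller. So your reckoning is 30.1 % for summer and 22.5 % for winter, each reading with a scatter of 1 point. The tank in noon holds a spread of ages, and this rule gives no figure for it.

**The forecast.** It names summer: winter 22 % (18 % to 26 %), summer 30 % (28.5 % to 31.5 %), noon 23 % (20 % to 26 %). On winter it says: “low early concentrations waste time”.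

**The result.** The best set-up is summer: winter 22.8 %, summer 30.0 %, noon 23.3 %.

    starting material + free catalyst ⇌ catalyst intermediate A (K = 36.0 M⁻¹, k = 39.0 M⁻¹ h⁻¹)
    catalyst intermediate A ⇌ catalyst intermediate B (K = 0.320, k = 34.0 h⁻¹)
    catalyst intermediate B ⇌ free catalyst + target (K = 0.0580 M, k = 0.400 h⁻¹)

**Lost age.** The undoing of catalyst intermediate B into catalyst intermediate A is the main reason that winter stops short: with it struck out, winter gives 91.8 % against 22.8 %. Winter with all its starting material present from the start gives 30.0 % against 22.8 %. The slow dosing costs 7.2 points, which is a part of what winter lacks. In catalyst age, that is 6.00 d against 10.0 d. A neighbour flask is winter with 1.70 mM of free catalyst, so its catalyst age is 10.2 d, and beta at 10.0 d suggests 30.1 %. The computed flask gives 29.4 %.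

All runs are simulated with constants of no real substance; noise was put on by code.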